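**Retrosynthetic overview**

- Ring numbering used here: cyclohexene C1 (quaternary; CH3 and the styryl carbon), C2, C3, C4(CH3)=C5, C6 (CH carrying the coumarin-8-yl group).
- Feature: the styryl carbon on C1 and the aryl group on C6 are cis, and the ring oxygen of that aryl group (ring B of the C6 coumarin) sits ortho to C6. Joining the styryl carbon, as a carbonyl, to that oxygen makes C1–C6 the C3–C4 bond of a cis-fused 3,4-dihydrocoumarin.
- Endgame, read backwards: the (E)-styryl C–aryl bond is cut (Heck reaction of a C1 vinyl group with 8-iodo-5,7-dimethoxycoumarin), then ring B of the C6 coumarin (ortho-formylation and intramolecular Wittig reaction on a phenol), then the vinyl group (lactol methylenation).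
- The cis-fused lactone comes from ring-closing metathesis (C4=C5). Its diene comes from a 3-(3-methylbut-3-enyl)-5,7-dimethoxycoumarin by adding vinyl (C5) to coumarin C4 and methyl (the C1 methyl) to coumarin C3 in one flask.
- Ring order: coumarin lactone (template, by intramolecular Horner–Wadsworth–Emmons reaction), cyclohexene (metathesis), lactone opened, ring B of the C6 coumarin annulated; the second coumarin arrives intact.

Key step: step 4

Remark: chlorotrimethylsilane is left out of the key step, since a silyl ketene acetal would not be methylated by iodomethane, and iodination of 5,7-dimethoxycoumarin is taken to occur at C8 (para to the 5-methoxy group, less hindered than C6).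

**Step 1**
Reactants: 1 triethyl phosphonoacetate; 2 4-bromo-2-methylbut-1-ene
Product: 3 ethyl 2-(diethoxyphosphoryl)-5-methylhex-5-enoate (racemic)
Conditions: NaH (1.0 equiv), 1 (1.2 equiv), DMF, 0 °C; then 2, NaI (cat.), 50 °C
Reagents that add atoms: none
Why: SN2 alkylation of the soft sodium phosphonoacetate carbanion by the primary homoallylic bromide (malonate-type C-alkylation) should outrun elimination to isoprene, and the slight excess of 1 limits dialkylation.

**Step 2**
Reactants: 3 ethyl 2-(diethoxyphosphoryl)-5-methylhex-5-enoate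
Product: 4 2-(diethoxyphosphoryl)-5-methylhex-5-enoic acid (racemic)
Conditions: LiOH·H2O, THF/H2O, 0 °C → rt; then aq. HCl to pH 2
Reagents that add atoms: lithium hydroxide, [Li+].[OH-]
Why: Saponification attacks the carboxylic ester far faster than the diethyl phosphonate esters and gives the acid needed to acylate the phenol.

**Step 3**
Reactants: 4 2-(diethoxyphosphoryl)-5-methylhex-5-enoic acid; 5 2-hydroxy-4,6-dimethoxybenzaldehyde
Product: 7 5,7-dimethoxy-3-(3-methylbut-3-en-1-yl)-2H-chromen-2-one, via aryl phosphonoalkanoate 6 (not isolated)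
Conditions: DCC (1.1 equiv), DMAP (10 mol%), CH2Cl2, 0 °C → rt; filter; then K2CO3, 18-crown-6 (cat.), MeCN, rt → 50 °C
Reagents that add atoms: none
Why: Steglich esterification of the phenol gives 6, whose phosphonate carbanion adds to the ortho formyl group and loses diethyl phosphate (intramolecular Horner–Wadsworth–Emmons reaction), so the C3=C4 bond forms inside the lactone ring and the cis aryl/carbonyl geometry of a coumarin is enforced without a thermal isomerisation.

**Step 4**
Reactants: 7 5,7-dimethoxy-3-(3-methylbut-3-en-1-yl)-2H-chromen-2-one; 8 vinylmagnesium bromide; 9 iodomethane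
Product: 11 (3S,4S)-4-ethenyl-5,7-dimethoxy-3-methyl-3-(3-methylbut-3-en-1-yl)-3,4-dihydro-2H-chromen-2-one, via bromomagnesium enolate 10 (not isolated)
Conditions: CuBr·SMe2 (10 mol%), (R)-1-[(Sp)-2-(dicyclohexylphosphino)ferrocenyl]ethyldiphenylphosphine (12 mol%), 8 (1.5 equiv, slow addition), t-BuOMe/CH2Cl2, −78 → −40 °C; then 9 (5 equiv), DMPU, −40 → 0 °C
Reagents that add atoms: none
Why: Proposed new method: the bisphosphine–vinylcopper species formed by transmetalation from 8 binds the C3=C4 bond of 7 as a π-complex, oxidative addition and reductive elimination make the C4–vinyl bond, and the bromomagnesium enolate 10 that remains is C-methylated by 9 once DMPU is added. The closest known reactions are the CuBr·SMe2/ferrocenyl bisphosphine-catalysed conjugate addition of alkyl Grignard reagents to 3-unsubstituted coumarins and copper-mediated conjugate addition with iodomethane trapping on unsaturated lactones, so the vinyl nucleophile and the 3-alkyl-5,7-dimethoxy acceptor are the extension. No ring is closed; two C–C bonds and two stereocentres are formed. C4 (S) is set by the chiral copper catalyst, which selects the enantioface of the C3=C4 bond (the ligand antipode is used if a pilot run shows the opposite sense). C3 (S) is set by the substrate: the peri 5-methoxy group forces the new vinyl group pseudoaxial, so 9 attacks the planar, fully substituted enolate from the opposite face, methyl ends up trans to vinyl and the butenyl chain cis to it. The step needs 1,4- over 1,2-addition, which the aryl enoate with its C3 substituent flanking the carbonyl should secure together with the soft copper reagent at low temperature, and C- over O-methylation, which the magnesium counter-ion and the soft iodide should secure.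

**Step 5**
Reactants: 11 (3S,4S)-4-ethenyl-5,7-dimethoxy-3-methyl-3-(3-methylbut-3-en-1-yl)-3,4-dihydro-2H-chromen-2-one
Product: 12 (6aS,10aS)-1,3-dimethoxy-6a,9-dimethyl-6a,7,8,10a-tetrahydro-6H-benzo[c]chromen-6-one (cis-fused)
Conditions: second-generation Grubbs catalyst RuCl2(=CHPh)(H2IMes)(PCy3) (5 mol%), CH2Cl2, 40 °C
Reagents that add atoms: none
Why: Ring-closing metathesis of the C4 vinyl group with the 1,1-disubstituted alkene of the cis-disposed butenyl chain should give the trisubstituted cyclohexene (C4=C5 of the target) with loss of ethylene; neither stereocentre is touched and the cis ring fusion follows from step 4.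

**Step 6**
Reactants: 12 (6aS,10aS)-1,3-dimethoxy-6a,9-dimethyl-6a,7,8,10a-tetrahydro-6H-benzo[c]chromen-6-one
Product: 13 (6aS,10aS)-1,3-dimethoxy-6a,9-dimethyl-6a,7,8,10a-tetrahydro-6H-benzo[c]chromen-6-ol (mixture of C6 epimers)
Conditions: i-Bu2AlH (1.1 equiv), CH2Cl2, −78 °C; aq. potassium sodium tartrate
Reagents that add atoms: none
Why: Partial reduction of the lactone at −78 °C should stop at the aluminium hemiacetal, which the adjacent quaternary centre shields until the quench, and give the lactol; the ring stereocentres are untouched and the new C6 centre is of no consequence.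

**Step 7**
Reactants: 13 (6aS,10aS)-1,3-dimethoxy-6a,9-dimethyl-6a,7,8,10a-tetrahydro-6H-benzo[c]chromen-6-ol
Product: 15 2-[(1R,6R)-6-ethenyl-3,6-dimethylcyclohex-2-en-1-yl]-3,5-dimethoxyphenol, via ring-opened hydroxy aldehyde 14 (not isolated)
Conditions: Ph3PCH3Br (3.5 equiv), KOt-Bu (3.3 equiv), THF, 0 °C; then 13, 0 °C → rt
Reagents that add atoms: methyltriphenylphosphonium bromide, C[P+](c1ccccc1)(c1ccccc1)c1ccccc1.[Br-]
Why: Wittig methylenation of the lactol through its ring-opened, non-enolisable α-quaternary aldehyde 14 (excess ylide also takes up the phenol proton) turns the former lactone carbon into the C1 vinyl group and frees the phenol; the low temperature guards the benzylic centre against retro-Michael epimerisation.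

**Step 8**
Reactants: 15 2-[(1R,6R)-6-ethenyl-3,6-dimethylcyclohex-2-en-1-yl]-3,5-dimethoxyphenol
Product: 16 3-[(1R,6R)-6-ethenyl-3,6-dimethylcyclohex-2-en-1-yl]-2-hydroxy-4,6-dimethoxybenzaldehyde
Conditions: MgCl2, Et3N, (CH2O)n, MeCN, reflux
Reagents that add atoms: paraformaldehyde (as formaldehyde), C=O
Why: In the magnesium-mediated ortho-formylation (Casnati–Skattebøl reaction) the magnesium phenoxide delivers formaldehyde to the only free ortho position, between OH and OMe, and a second formaldehyde accepts the hydride; these conditions leave both alkenes alone.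

**Step 9**
Reactants: 16 3-[(1R,6R)-6-ethenyl-3,6-dimethylcyclohex-2-en-1-yl]-2-hydroxy-4,6-dimethoxybenzaldehyde
Product: 18 8-[(1R,6R)-6-ethenyl-3,6-dimethylcyclohex-2-en-1-yl]-5,7-dimethoxy-2H-chromen-2-one, via aryl phosphoranylideneacetate 17 (not isolated)
Conditions: Ph3P=C=C=O (1.3 equiv), toluene, 90 °C
Reagents that add atoms: (triphenylphosphoranylidene)ketene, O=C=C=P(c1ccccc1)(c1ccccc1)c1ccccc1
Why: The phenol adds across the ketene C=C bond to give ester ylide 17, which closes onto the ortho aldehyde by intramolecular Wittig reaction; the ring enforces the cis alkene, so ring B of the C6 coumarin should form under neutral conditions well below the temperature at which the 1,5-diene could undergo Cope rearrangement.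

**Step 10**
Reactants: 19 5,7-dimethoxy-2H-chromen-2-one
Product: 20 8-iodo-5,7-dimethoxy-2H-chromen-2-one
Conditions: N-iodosuccinimide (1.05 equiv), CF3CO2H (cat.), MeCN, 0 °C → rt, dark
Reagents that add atoms: N-iodosuccinimide, O=C1CCC(=O)N1I
Why: Electrophilic aromatic iodination should go to C8, which is para to the 5-methoxy group, ortho to the 7-methoxy group and less hindered than C6 between two methoxy groups.

**Step 11**
Reactants: 18 8-[(1R,6R)-6-ethenyl-3,6-dimethylcyclohex-2-en-1-yl]-5,7-dimethoxy-2H-chromen-2-one; 20 8-iodo-5,7-dimethoxy-2H-chromen-2-one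
Product: 21 8-[(E)-2-[(1R,2R)-2-(5,7-dimethoxy-2-oxo-2H-chromen-8-yl)-1,4-dimethylcyclohex-3-en-1-yl]ethenyl]-5,7-dimethoxy-2H-chromen-2-one (CNP0164660.2)
Conditions: Pd(OAc)2 (10 mol%), Bu4NCl (1 equiv), NaHCO3 (2.5 equiv), DMF, 85 °C
Reagents that add atoms: none
Why: In the Heck reaction the arylpalladium species formed from 20 and zerovalent palladium inserts the terminal vinyl group with aryl on the CH2 terminus, and because the allylic carbon is quaternary syn β-hydride elimination can only take the benzylic hydrogen, which should give the (E)-styrene without double-bond migration; the trisubstituted ring alkene and the coumarin C3=C4 bonds are far less reactive.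

**Compound list**

1 | triethyl phosphonoacetate | CCOC(=O)CP(=O)(OCC)OCC | starting material
2 | 4-bromo-2-methylbut-1-ene | C=C(C)CCBr | starting material
3 | ethyl 2-(diethoxyphosphoryl)-5-methylhex-5-enoate (racemic) | C=C(C)CCC(C(=O)OCC)P(=O)(OCC)OCC | intermediate
4 | 2-(diethoxyphosphoryl)-5-methylhex-5-enoic acid (racemic) | C=C(C)CCC(C(=O)O)P(=O)(OCC)OCC | intermediate
5 | 2-hydroxy-4,6-dimethoxybenzaldehyde | COc1cc(O)c(C=O)c(OC)c1 | starting material
6 | 2-formyl-3,5-dimethoxyphenyl 2-(diethoxyphosphoryl)-5-methylhex-5-enoate | C=C(C)CCC(C(=O)Oc1cc(OC)cc(OC)c1C=O)P(=O)(OCC)OCC | intermediate (not isolated)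
7 | 5,7-dimethoxy-3-(3-methylbut-3-en-1-yl)-2H-chromen-2-one | C=C(C)CCc1cc2c(OC)cc(OC)cc2oc1=O | intermediate
8 | vinylmagnesium bromide | C=C[Mg]Br | starting material
9 | iodomethane | CI | starting material
10 | bromomagnesium (4S)-4-ethenyl-5,7-dimethoxy-3-(3-methylbut-3-en-1-yl)-4H-chromen-2-olate | C=C[C@H]1c2c(OC)cc(OC)cc2OC(O[Mg]Br)=C1CCC(C)=C | intermediate (not isolated)
11 | (3S,4S)-4-ethenyl-5,7-dimethoxy-3-methyl-3-(3-methylbut-3-en-1-yl)-3,4-dihydro-2H-chromen-2-one (vinyl and butenyl cis) | O=C2Oc1cc(OC)cc(OC)c1[C@H](C=C)[C@]2(C)CCC(C)=C | intermediate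
12 | (6aS,10aS)-1,3-dimethoxy-6a,9-dimethyl-6a,7,8,10a-tetrahydro-6H-benzo[c]chromen-6-one | O=C2Oc1cc(OC)cc(OC)c1[C@@H]3C=C(C)CC[C@]23C | intermediate
13 | (6aS,10aS)-1,3-dimethoxy-6a,9-dimethyl-6a,7,8,10a-tetrahydro-6H-benzo[c]chromen-6-ol (C6 epimers) | OC2Oc1cc(OC)cc(OC)c1[C@@H]3C=C(C)CC[C@]23C | intermediate
14 | (1S,2S)-2-(2-hydroxy-4,6-dimethoxyphenyl)-1,4-dimethylcyclohex-3-ene-1-carbaldehyde | Oc1cc(OC)cc(OC)c1[C@@H]2C=C(C)CC[C@]2(C)C=O | intermediate (not isolated)
15 | 2-[(1R,6R)-6-ethenyl-3,6-dimethylcyclohex-2-en-1-yl]-3,5-dimethoxyphenol | Oc1cc(OC)cc(OC)c1[C@@H]2C=C(C)CC[C@]2(C)C=C | intermediate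
16 | 3-[(1R,6R)-6-ethenyl-3,6-dimethylcyclohex-2-en-1-yl]-2-hydroxy-4,6-dimethoxybenzaldehyde | O=Cc1c(OC)cc(OC)c([C@@H]2C=C(C)CC[C@]2(C)C=C)c1O | intermediate
17 | 2-[(1R,6R)-6-ethenyl-3,6-dimethylcyclohex-2-en-1-yl]-6-formyl-3,5-dimethoxyphenyl (triphenylphosphoranylidene)acetate | O=Cc1c(OC)cc(OC)c([C@@H]2C=C(C)CC[C@]2(C)C=C)c1OC(=O)C=P(c1ccccc1)(c1ccccc1)c1ccccc1 | intermediate (not isolated)
18 | 8-[(1R,6R)-6-ethenyl-3,6-dimethylcyclohex-2-en-1-yl]-5,7-dimethoxy-2H-chromen-2-one | O=c1ccc2c(OC)cc(OC)c([C@@H]3C=C(C)CC[C@]3(C)C=C)c2o1 | intermediate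
19 | 5,7-dimethoxy-2H-chromen-2-one | COc1cc(OC)c2ccc(=O)oc2c1 | starting material
20 | 8-iodo-5,7-dimethoxy-2H-chromen-2-one | COc1cc(OC)c2ccc(=O)oc2c1I | intermediate
21 | 8-[(E)-2-[(1R,2R)-2-(5,7-dimethoxy-2-oxo-2H-chromen-8-yl)-1,4-dimethylcyclohex-3-en-1-yl]ethenyl]-5,7-dimethoxy-2H-chromen-2-one | COc1cc(OC)c2ccc(=O)oc2c1/C=C/[C@@]1(C)CCC(C)=C[C@H]1c1c(OC)cc(OC)c2ccc(=O)oc12 | target

**Step count**

Total: 11 steps. Longest linear sequence: 10 steps (steps 1–9 and 11); step 10 is a one-step side branch.

**Steps most likely to fail**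

1. Step 4 (the step carrying the new method). The α-alkyl, doubly donor-substituted acceptor may be too unreactive, so that 1,2-addition and lactone opening compete; enantioface control may erode with the vinyl nucleophile; the aryl ester enolate may fragment to a ketene and phenoxide before it is methylated. The fallback sets out from 19 and rejoins at 11, and makes the two bonds in separate, known operations. Rhodium-catalysed asymmetric 1,4-addition of potassium vinyltrifluoroborate K[CH2=CHBF3] to 19 (Rh(acac)(C2H4)2, Segphos enantiomer chosen for the 4S product, dioxane/H2O, 60 °C) should give (4S)-4-ethenyl-5,7-dimethoxy-3,4-dihydro-2H-chromen-2-one F1; 3-unsubstituted coumarins are an established substrate class for this addition of organoboron reagents. Its lithium enolate (LiN(SiMe3)2, THF, −78 °C) is alkylated anti to the vinyl group by 4-iodo-2-methylbut-1-ene F2 (from 2 with NaI in acetone, Finkelstein reaction) to give (3R,4R)-4-ethenyl-5,7-dimethoxy-3-(3-methylbut-3-en-1-yl)-3,4-dihydro-2H-chromen-2-one F3 (3,4-trans). A second enolisation and methylation with 9 (LiN(SiMe3)2, DMPU, THF, −78 °C), again anti to vinyl, should give 11.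

2. Step 11. Oxidative addition and alkene insertion may be slow with the di-ortho-substituted, electron-rich iodide and the neopentyl-type alkene, and reductive deiodination may then take over. The fallback sets out from 18 and rejoins at 21, and reverses the roles of the partners. Cross-metathesis of 18 with vinylboronic acid pinacol ester (second-generation Hoveyda–Grubbs catalyst RuCl2(=CH-C6H4-2-O-i-Pr)(H2IMes), CH2Cl2, 40 °C) should give 5,7-dimethoxy-8-[(1R,6R)-3,6-dimethyl-6-[(E)-2-(4,4,5,5-tetramethyl-1,3,2-dioxaborolan-2-yl)ethenyl]cyclohex-2-en-1-yl]-2H-chromen-2-one F4. Suzuki–Miyaura coupling of F4 with 20 (Pd(dppf)Cl2, K3PO4, dioxane/H2O, 70 °C) should give 21 with the E geometry retained.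

3. Step 6. The aluminium hemiacetal may collapse early, because the aryloxide is a good leaving group, and the freed aldehyde would then be reduced further to the diol. The fallback sets out from 12 and rejoins at 13, and holds the aldehyde oxidation level by chelation instead of by temperature. Opening of 12 with the magnesium amide from MeNH(OMe)·HCl and i-PrMgCl (THF, −20 → 0 °C) should give (1S,2S)-2-(2-hydroxy-4,6-dimethoxyphenyl)-N-methoxy-N,1,4-trimethylcyclohex-3-ene-1-carboxamide F5. Reduction with LiAlH4 (THF, −78 → 0 °C, one extra equivalent for the phenol) gives a chelated tetrahedral intermediate that releases aldehyde 14 only on work-up, where it closes to 13.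

**Further compounds**

F1 | step 4 | (4S)-4-ethenyl-5,7-dimethoxy-3,4-dihydro-2H-chromen-2-one | O=C2Oc1cc(OC)cc(OC)c1[C@H](C=C)C2
F2 | step 4 | 4-iodo-2-methylbut-1-ene | C=C(C)CCI
F3 | step 4 | (3R,4R)-4-ethenyl-5,7-dimethoxy-3-(3-methylbut-3-en-1-yl)-3,4-dihydro-2H-chromen-2-one | O=C2Oc1cc(OC)cc(OC)c1[C@H](C=C)[C@H]2CCC(C)=C
F4 | step 11 | 5,7-dimethoxy-8-[(1R,6R)-3,6-dimethyl-6-[(E)-2-(4,4,5,5-tetramethyl-1,3,2-dioxaborolan-2-yl)ethenyl]cyclohex-2-en-1-yl]-2H-chromen-2-one | O=c1ccc2c(OC)cc(OC)c([C@@H]3C=C(C)CC[C@]3(C)/C=C/B4OC(C)(C)C(C)(C)O4)c2o1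
F5 | step 6 | (1S,2S)-2-(2-hydroxy-4,6-dimethoxyphenyl)-N-methoxy-N,1,4-trimethylcyclohex-3-ene-1-carboxamide | Oc1cc(OC)cc(OC)c1[C@@H]2C=C(C)CC[C@]2(C)C(=O)N(C)OC
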